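## Structural features

The target 28 is a sesquilignan built on a cis-fused 3,7-dioxabicyclo[3.3.0]octane (furofuran): ring A (C7–O–C9'–C8'–C8) and ring B (C7'–O–C9–C8–C8') share the C8–C8' bond. Ring A carries a guaiacyl group on C7 on the convex (exo) face and ring B carries a 3,5-dimethoxy-4-oxyphenyl group (ring C) on C7' on the concave (endo) face, so the four contiguous stereocentres read 7R, 8S, 8'S, 7'S and the two halves of the core are not equivalent. The 4-oxygen of ring C is bound to C8'' of a threo (7''R,8''R) arylglycerol chain that bears a second syringyl ring (ring D, free phenol) and a secondary hydroxyl on C7'' and a primary hydroxyl on C9''; this pair of neighbouring stereocentres is insulated from the core by ring C and cannot be induced by it. Fragile sites are the benzylic C–O bonds at C7 and C7' beside para-oxygenated arenes (acid ionisation, hydrogenolysis, drift of the endo centre C7' to the more stable exo arrangement), the 4-hydroxybenzyl alcohol at C7'' (quinone methide formation) and the two oxidisable phenols. The real difficulty is the unsymmetrical core with one exo and one endo aryl group, which excludes any dimerisation logic, together with the need to bring in the side chain enantiopure and to finish under non-acidic, non-reductive conditions. The key step exploits ring B: its O–C9 bond and the C7'–C8' pair correspond to a 1-aroylcyclopropane fused to the ring A lactone, in which C9 is the cyclopropane methylene and C8' lies between the lactone carbonyl C9' and the aroyl carbonyl C7'. Ring expansion gives the C7'=C8' enol ether, and its saturation from the convex face places the ring C aryl group endo.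

## Logic of the disconnections

28 to 27. The four O–Si bonds (two phenolic, C7''–O, C9''–O) are cut. Fluoride cleavage is the only final operation that is neither acidic nor reductive, and all earlier steps then handle a non-polar compound without free phenols. The forward step must be buffered so that C7, C7' and C7'' are not disturbed.

27 to 25 (through 26). The O–C9' bond of ring A is cut. Cutting at the primary carbon rather than at C7 means the forward etherification never breaks the benzylic C7–O bond, so C7 is retained. Ring A becomes a 1,4-diol; the forward step must sulfonylate only the primary hydroxyl.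

25 to 24. C9' is returned to the carboxyl level and rejoined to the C7 oxygen. The lactone carbonyl is the second acceptor that the cyclopropane will need, and it makes the bicycle rigid and cup-shaped. The forward hydride reduction must spare alkyl and aryl silyl ethers.

24 to 23. The C7'–H and C8'–H bonds are cut, introducing the C7'=C8' enol ether. Both stereocentres then arise in one syn addition whose face is dictated by the cis ring fusion. Two stereocentres are removed; the forward step must saturate a tetrasubstituted push–pull alkene without cleaving benzylic C–O bonds.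

23 to 21. The O–C9 bond is cut and C9 is reconnected to C8'. Ring B and its oxygen then come from an aroyl group on a cyclopropane that already holds C8, and no stereocentre is created in the forward step. The demand is opening at C9 rather than C8 and closure through the ketone oxygen.

21 to 20 to 19. The C8'–C8 and C8'–C9 bonds are cut (carbene plus alkene), then the diazo group is removed. One step forms ring A and the cyclopropane and sets C8 relative to C7. The precursor is an acyclic β-keto ester; the forward step needs facial control from C7 and preference for the alkene over the arenes.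

19 to 4 and 17, then 17 to 15 and 16. The ester O–C9' bond and the C7'–C8' acyl bond are cut. This is the convergent union of the two halves, with 16 supplying C8' and C9'. The acylation must not ionise the sensitive allylic alcohol.

4 to 3 to 2 to 1. The C7–C8 bond is cut (vinyl addition to an aldehyde) and C7 is fixed by kinetic resolution. This traces the guaiacyl half to a purchasable aldehyde in three steps; the resolution must leave the R alcohol.

15 to 13 (through 14), 13 to 12, 12 to 11. The aryl–carboxyl bond is cut with an aryl bromide as latent carboxyl, so no ester has to be hydrolysed beside a phenolic silyl ether. Then the two O–Si bonds and the C9''–N acyl bond are cut. The demands are a clean halogen–metal exchange and a reduction selective for the imide.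

11 to 9 and 6, 9 to 7 and 8, 6 to 5. The C7''–C8'' bond is cut as an auxiliary-controlled aldol, which makes both side-chain stereocentres at once with the aryl ether oxygen already on C8''. No substitution at a stereocentre is needed later. The forward step must give the syn (threo) adduct in the 2S,3R sense.

## Other disconnections considered

Alternative 1: The cut removes C7–C8 and C7'–C8', detaching both aryl-bearing carbons from a four-carbon lactone. In the forward sense, lithiated dithiane A3 would add to the β-carbon of the chiral-pool butenolide A2 anti to its trityloxymethyl group, and the lactone enolate would be trapped by aldehyde A4 anti to the new substituent, giving lactone A1.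
- In its favour: three fragments and the centres C8, C8' and C7' are assembled in one flask under substrate control from a purchasable stereocentre. There is no diazo compound and no hydrogenation, and the side chain enters one oxidation level lower (A4 would come from 14 by formylation).
- Against it here: C7 arrives as a dithioketal that must be unmasked beside electron-rich arenes and then reduced with facial control. The stereocentre of A2 is a sacrificial carbon, so detritylation, lactone reduction and glycol cleavage are needed before C9 has the right oxidation level. The C7' carbinol rests on an open aldol transition state, expected to be the weakest element.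
- Comparison: on structure, both plans give the same 8,8' relationship, but the chosen plan obtains C7' and C8' in one syn addition governed by ring fusion. On mechanism, this is strongly basic ionic chemistry against carbenoid chemistry and a neutral rearrangement. On step economy, A1 is reached quickly but about eight operations would follow it, against four after 23. In convergence, and in avoiding a resolution that discards half of 3, the alternative is the better of the two.

Alternative 2: The cut is at O–C9, C8–C8' and the acyl O–C7 bond, so both rings are assembled around a malonate carbon that becomes C8. In the forward sense, the alkoxide of epoxy alcohol A6 would add to dimethyl methylenemalonate A7, the malonate anion would open the epoxide at C8' with inversion, and the freed C9' alkoxide would lactonise to A5.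
- In its favour: two rings and three bonds form in one operation without a metal carbene. The C7'/C8' relationship would follow from a stereospecific SN2 opening and not from facial selection; on the security of the endo centre this alternative is the better one.
- Against it here: in A5, C7 is a carbonyl carbon and the guaiacyl group is still missing. An aryl nucleophile must be added to the lactone and the lactol reduced, which creates C7 late and usually under Lewis acid, where C7' can ionise. The extra ester on C8 must be removed by hot dealkoxycarbonylation. A7 polymerises readily and the oxa-Michael addition of a hindered benzylic alkoxide is reversible. A6 needs the complete side chain before a second asymmetric oxidation on the most valuable fragment.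
- Comparison: on structure, the chosen plan fixes C7 first and never touches it, whereas this one fixes C7' first and leaves C7 to the end. On mechanism, this is an anionic cascade against a catalytic rearrangement that creates no stereocentre. On step economy, about four steps would follow A5, which is equal to the four after 23.

Alternative 3: The cut is the C7'–C8' bond alone. In the forward sense, a dirhodium carboxylate catalyst would convert diazo lactone A9 into a carbenoid at C8' that inserts into a benzylic C–H bond of the ring C methylene ether, closing ring B and giving furofuranone A8, which is the same compound as 24.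
- In its favour: A8 would be reached without ring expansion and without hydrogenating a tetrasubstituted alkene, and the side-chain fragment is needed only at the benzylic alcohol level. Three steps would follow the key step, against four in the chosen plan; on this count and in avoiding the hydrogenation the alternative is the better one.
- Against it here: insertion must compete with oxonium ylide formation at the ether oxygen, attack on three electron-rich arenes and insertion at C7–H. The endo/exo outcome would be set kinetically in a flexible transition state. A9 needs a deacylative diazo transfer, so an acyl group is built in only to be discarded, whereas in the chosen plan the activating aroyl group is ring C itself. The C–C bond would be made last, on the fully elaborated fragment.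
- Comparison: on structure, both use the same ring A lactone. On mechanism, both use a rhodium carbenoid, but the chosen plan asks it only for an early alkene cyclopropanation and then relies on a stereochemically neutral rearrangement and a ring-fusion-controlled syn addition.

Key step: step 14

Remarks on the chemistry:
- Lignan numbering is used as defined above. ArG = 3-methoxy-4-(triisopropylsilyloxy)phenyl. ArC = 3,5-dimethoxy-4-{[(1R,2R)-1,3-bis(tert-butyldimethylsilyloxy)-1-[3,5-dimethoxy-4-(triisopropylsilyloxy)phenyl]propan-2-yl]oxy}phenyl.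
- Correction: the ring closed in the key step has its sp3 carbons at C8 and C9 and its aryl group on the enol ether carbon C7'. It is therefore a 5-aryl-2,3-dihydrofuran, not a 2-aryl-2,3-dihydrofuran. C7 stems from the resolved alcohol; only C8 comes from the cyclopropanation.
- Precursor design: both phenols are carried as triisopropylsilyl ethers, because a phenolic tert-butyldimethylsilyl ether between two methoxy groups would be the group most at risk in hot amine/DMSO. C7' is introduced from an aryl bromide.
- Assumption: 7 and 8 are purchasable.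

## Route

Step 1
Reactants: 1 vanillin
Product: 2 3-methoxy-4-(triisopropylsilyloxy)benzaldehyde
Conditions: TIPSCl, imidazole, DMF, rt
Reagents that add atoms: triisopropylsilyl chloride, CC(C)[Si](Cl)(C(C)C)C(C)C
Why: Silyl ether formation on the phenol; the bulky silyl group survives Grignard, Lewis acid, amine and hydride steps and is removed by fluoride at the end.

Step 2
Reactants: 2 3-methoxy-4-(triisopropylsilyloxy)benzaldehyde
Product: 3 racemic 1-ArG-prop-2-en-1-ol
Conditions: CH2=CHMgBr, THF, −78 → 0 °C; aq. NH4Cl
Reagents that add atoms: vinylmagnesium bromide, C=C[Mg]Br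
Why: Grignard 1,2-addition to the aldehyde forms the C7–C8 bond; C7 is formed racemic and is resolved in the next step.

Step 3
Reactants: 3 racemic 1-ArG-prop-2-en-1-ol
Product: 4 (R)-1-ArG-prop-2-en-1-ol
Conditions: Ti(OiPr)4 (0.2 equiv), D-(−)-DIPT (0.25 equiv), t-BuOOH (0.65 equiv), 4 Å MS, CH2Cl2, −20 °C
Reagents that add atoms: none
Why: Sharpless kinetic resolution of a secondary allylic alcohol; with the D-(−)-tartrate the S enantiomer should be epoxidised faster (to the erythro epoxy alcohol), so the R alcohol is recovered and its purity rises when the reaction is run past half conversion; this fixes C7.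

Step 4
Reactants: 5 syringaldehyde
Product: 6 3,5-dimethoxy-4-(triisopropylsilyloxy)benzaldehyde
Conditions: TIPSCl, imidazole, DMAP (cat.), DMF, 40 °C
Reagents that add atoms: triisopropylsilyl chloride, CC(C)[Si](Cl)(C(C)C)C(C)C
Why: Silyl ether formation on the hindered ring D phenol; the same group as on the guaiacyl ring gives one uniform, robust phenol protection.

Step 5
Reactants: 7 4-bromo-2,6-dimethoxyphenol; 8 (S)-4-benzyl-3-(chloroacetyl)oxazolidin-2-one
Product: 9 (S)-4-benzyl-3-[2-(4-bromo-2,6-dimethoxyphenoxy)acetyl]oxazolidin-2-one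
Conditions: K2CO3, NaI (cat.), acetone, 50 °C
Reagents that add atoms: none
Why: Williamson ether synthesis; the phenoxide displaces the carbonyl-activated primary chloride (iodide catalysis) far faster than carbonate or phenoxide attacks the imide carbonyls, and the bromine serves as the latent carboxyl carbon C7'.

Step 6
Reactants: 9 (S)-4-benzyl-3-[2-(4-bromo-2,6-dimethoxyphenoxy)acetyl]oxazolidin-2-one; 6 3,5-dimethoxy-4-(triisopropylsilyloxy)benzaldehyde
Product: 11 (S)-4-benzyl-3-[(2S,3R)-2-(4-bromo-2,6-dimethoxyphenoxy)-3-hydroxy-3-[3,5-dimethoxy-4-(triisopropylsilyloxy)phenyl]propanoyl]oxazolidin-2-one, via dibutylboron Z-enolate 10 (not isolated)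
Conditions: Bu2BOTf, i-Pr2NEt, CH2Cl2, −78 → 0 °C; then 6, −78 → 0 °C; pH 7 buffer, MeOH, H2O2, 0 °C
Reagents that add atoms: none
Why: Evans syn-aldol reaction; the Z-boron enolate reacts through a chair Zimmerman–Traxler transition state on the face away from the benzyl group of the S auxiliary, which should give the 2S,3R syn adduct, i.e. the threo 7''R,8''R pair with the aryl ether oxygen already on C8''.

Step 7
Reactants: 11 syn-aldol adduct
Product: 12 (1R,2R)-2-(4-bromo-2,6-dimethoxyphenoxy)-1-[3,5-dimethoxy-4-(triisopropylsilyloxy)phenyl]propane-1,3-diol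
Conditions: LiBH4, MeOH (1 equiv), THF, 0 °C
Reagents that add atoms: none
Why: Reductive cleavage of the N-acyl oxazolidinone; the exocyclic imide carbonyl is much more electrophilic than the carbamate, the aryl bromide and aryl silyl ether are inert, and neither stereocentre is touched.

Step 8
Reactants: 12 (1R,2R)-diol
Product: 13 5-bromo-2-{[(1R,2R)-1,3-bis(tert-butyldimethylsilyloxy)-1-[3,5-dimethoxy-4-(triisopropylsilyloxy)phenyl]propan-2-yl]oxy}-1,3-dimethoxybenzene
Conditions: TBSOTf, 2,6-lutidine, CH2Cl2, −78 → 0 °C
Reagents that add atoms: tert-butyldimethylsilyl triflate, CC(C)(C)[Si](C)(C)OS(=O)(=O)C(F)(F)F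
Why: Silylation of the primary and the secondary benzylic hydroxyl with a silyl triflate and a hindered base; the buffered, cold conditions avoid ionisation of the electron-rich benzylic position.

Step 9
Reactants: 13 aryl bromide
Product: 15 ArC-carboxylic acid (4-{[(1R,2R)-1,3-bis(tert-butyldimethylsilyloxy)-1-[3,5-dimethoxy-4-(triisopropylsilyloxy)phenyl]propan-2-yl]oxy}-3,5-dimethoxybenzoic acid), via aryllithium 14 (not isolated)
Conditions: n-BuLi, THF, −78 °C; CO2 (g), −78 °C → rt; aq. citric acid
Reagents that add atoms: carbon dioxide, O=C=O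
Why: Bromine–lithium exchange is faster than any deprotonation at −78 °C, and carboxylation of the aryllithium gives the acid directly; silyl ethers tolerate butyllithium at this temperature and the mild acidic work-up.

Step 10
Reactants: 15 ArC-carboxylic acid; 16 Meldrum's acid
Product: 17 5-[ArC(hydroxy)methylidene]-2,2-dimethyl-1,3-dioxane-4,6-dione
Conditions: EDC·HCl, DMAP, CH2Cl2, 0 °C → rt; cold 5% aq. KHSO4 wash
Reagents that add atoms: none
Why: Carbodiimide/DMAP C-acylation of Meldrum's acid gives the stable enol of the acyl derivative, which forms the C7'–C8' bond and brings in C8' and C9'.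

Step 11
Reactants: 17 acyl Meldrum's acid; 4 (R)-1-ArG-prop-2-en-1-ol
Product: 19 (R)-1-ArG-prop-2-en-1-yl 3-ArC-3-oxopropanoate, via aroylketene 18 (not isolated)
Conditions: toluene, 85 °C
Reagents that add atoms: none
Why: Thermolysis of the acyl Meldrum's acid expels acetone and CO2 to give the aroylketene, which is trapped by the hydroxyl of 4; the C7–O bond of 4 is not broken, so C7 keeps its configuration.

Step 12
Reactants: 19 β-keto ester
Product: 20 (R)-1-ArG-prop-2-en-1-yl 2-diazo-3-ArC-3-oxopropanoate
Conditions: p-ABSA, Et3N, MeCN, 0 °C → rt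
Reagents that add atoms: 4-acetamidobenzenesulfonyl azide, CC(=O)Nc1ccc(cc1)S(=O)(=O)N=[N+]=[N-]
Why: Regitz diazo transfer to the doubly activated methylene C8' of the β-keto ester under mild amine base.

Step 13
Reactants: 20 α-diazo-β-keto ester
Product: 21 (1S,4R,5R)-1-(ArC-carbonyl)-4-ArG-3-oxabicyclo[3.1.0]hexan-2-one
Conditions: Rh2(OAc)4 (2 mol%), CH2Cl2, reflux, slow addition
Reagents that add atoms: none
Why: Rhodium-carbenoid intramolecular cyclopropanation of the allyl ester forms C8'–C8 and C8'–C9 and closes the ring A lactone with enforced cis fusion; the alkene should react in the conformer with C7–H eclipsing the vinyl group (least allylic strain), which puts the aryl group trans to the cyclopropane methylene and so sets C8 relative to C7.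

Step 14
Reactants: 21 cyclopropane-fused keto lactone
Product: 23 (5S,6R)-2-ArC-6-ArG-3,7-dioxabicyclo[3.3.0]oct-1-en-8-one, via ammonium enolate zwitterion 22 (not isolated)
Conditions: DABCO (0.3 equiv), anhydrous DMSO, 100 °C
Reagents that add atoms: none
Why: Nucleophile-catalysed Cloke–Wilson rearrangement: DABCO attacks the cyclopropane methylene C9 in an SN2 (homoconjugate) opening, the C8'–C9 bond breaks into the lactone and aroyl carbonyls, and the ammonium enolate 22 results. The oxygen of the aroyl enolate then displaces the ammonium group at C9 in a 5-exo-tet closure (enolate C=C inside the new ring), which forms the O–C9 bond, closes ring B and releases the catalyst. The closest known reaction type is the amine-, phosphine- or halide-catalysed ring expansion of 1-acylcyclopropane-1-carboxylates to 2,3-dihydrofuran-4-carboxylates. No stereocentre is created: C8' becomes trigonal and C7 and C8 are not involved, so their spatial arrangement is carried over (C8 changes descriptor only because substituent ranking changes). Regioselective opening is needed and is secured by sterics, since C9 is a methylene whereas C8 is a methine flanked by C7 and the quaternary C8'. Closure on oxygen rather than carbon is needed; C-closure only regenerates 21, which re-enters the cycle, while O-closure is irreversible. Closure through the lactone oxygen would give a strained bicyclic ketene acetal and is not expected.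

Step 15
Reactants: 23 dihydrofuran-fused lactone
Product: 24 (1R,2S,5S,6R)-2-ArC-6-ArG-3,7-dioxabicyclo[3.3.0]octan-8-one
Conditions: H2 (5 bar), 5% Rh/Al2O3, EtOAc, rt
Reagents that add atoms: none
Why: Heterogeneous syn hydrogenation of the aryl-conjugated enol ether; only delivery from the convex face (the face of H8) can give a cis-fused bicycle, so H8' and H7' enter syn to H8 and the ring C aryl group is placed endo; Rh/Al2O3 is chosen because it saturates enol ethers with little benzylic C–O hydrogenolysis.

Step 16
Reactants: 24 furofuranone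
Product: 25 (R)-ArG-[(3S,4S,5S)-5-ArC-4-(hydroxymethyl)oxolan-3-yl]methanol
Conditions: LiAlH4, THF, 0 °C; aq. KNaC4H4O6 work-up
Reagents that add atoms: none
Why: Hydride reduction of the γ-lactone to the 1,4-diol; at 0 °C the alkyl and aryl silyl ethers survive and no stereocentre is affected.

Step 17
Reactants: 25 diol
Product: 27 (1S,2S,5S,6R)-2-ArC-6-ArG-3,7-dioxabicyclo[3.3.0]octane, via primary mesylate 26 (not isolated)
Conditions: MsCl (1.1 equiv), Et3N, CH2Cl2, 0 °C → rt
Reagents that add atoms: none
Why: Selective sulfonylation of the primary C9' hydroxyl followed by 5-exo-tet Williamson cyclisation by the benzylic C7 hydroxyl closes ring A; the C7–O bond is never broken, so C7 is retained, and even an ionising pathway would converge on the same, more stable exo aryl group.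

Step 18
Reactants: 27 tetrasilyl ether
Product: 28 target, (1S,2S,5S,6R)-6-(4-hydroxy-3-methoxyphenyl)-2-{4-[(1R,2R)-1,3-dihydroxy-1-(4-hydroxy-3,5-dimethoxyphenyl)propan-2-yl]oxy-3,5-dimethoxyphenyl}-3,7-dioxabicyclo[3.3.0]octane
Conditions: TBAF, AcOH (1:1), THF, 0 °C → rt
Reagents that add atoms: none
Why: Fluoride cleavage of all four Si–O bonds; acetic acid buffering keeps the medium near neutral so that the endo benzylic ether C7' and the 4-hydroxybenzyl alcohol at C7'' are not epimerised.

## Compound list

1 | vanillin | COc1cc(C=O)ccc1O | starting material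
2 | 3-methoxy-4-(triisopropylsilyloxy)benzaldehyde | COc1cc(C=O)ccc1O[Si](C(C)C)(C(C)C)C(C)C | intermediate
3 | racemic 1-ArG-prop-2-en-1-ol | COc1cc(C(O)C=C)ccc1O[Si](C(C)C)(C(C)C)C(C)C | intermediate
4 | (R)-1-ArG-prop-2-en-1-ol | COc1cc([C@H](O)C=C)ccc1O[Si](C(C)C)(C(C)C)C(C)C | intermediate
5 | syringaldehyde | COc1cc(C=O)cc(OC)c1O | starting material
6 | 3,5-dimethoxy-4-(triisopropylsilyloxy)benzaldehyde | COc1cc(C=O)cc(OC)c1O[Si](C(C)C)(C(C)C)C(C)C | intermediate
7 | 4-bromo-2,6-dimethoxyphenol | COc1cc(Br)cc(OC)c1O | starting material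
8 | (S)-4-benzyl-3-(chloroacetyl)oxazolidin-2-one | O=C(CCl)N1C(=O)OC[C@@H]1Cc1ccccc1 | starting material
9 | (S)-4-benzyl-3-[2-(4-bromo-2,6-dimethoxyphenoxy)acetyl]oxazolidin-2-one | COc1cc(Br)cc(OC)c1OCC(=O)N1C(=O)OC[C@@H]1Cc1ccccc1 | intermediate
10 | dibutylboron Z-enolate of 9 | CCCCB(CCCC)O/C(=C\Oc1c(OC)cc(Br)cc1OC)N1C(=O)OC[C@@H]1Cc1ccccc1 | intermediate
11 | (S)-4-benzyl-3-[(2S,3R)-2-(4-bromo-2,6-dimethoxyphenoxy)-3-hydroxy-3-[3,5-dimethoxy-4-(triisopropylsilyloxy)phenyl]propanoyl]oxazolidin-2-one | COc1cc(Br)cc(OC)c1O[C@H](C(=O)N1C(=O)OC[C@@H]1Cc1ccccc1)[C@H](O)c1cc(OC)c(O[Si](C(C)C)(C(C)C)C(C)C)c(OC)c1 | intermediate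
12 | (1R,2R)-2-(4-bromo-2,6-dimethoxyphenoxy)-1-[3,5-dimethoxy-4-(triisopropylsilyloxy)phenyl]propane-1,3-diol | COc1cc(Br)cc(OC)c1O[C@H](CO)[C@H](O)c1cc(OC)c(O[Si](C(C)C)(C(C)C)C(C)C)c(OC)c1 | intermediate
13 | 5-bromo-2-{[(1R,2R)-1,3-bis(tert-butyldimethylsilyloxy)-1-[3,5-dimethoxy-4-(triisopropylsilyloxy)phenyl]propan-2-yl]oxy}-1,3-dimethoxybenzene | COc1cc(Br)cc(OC)c1O[C@H](CO[Si](C)(C)C(C)(C)C)[C@H](O[Si](C)(C)C(C)(C)C)c1cc(OC)c(O[Si](C(C)C)(C(C)C)C(C)C)c(OC)c1 | intermediate
14 | aryllithium from 13 (lithium in place of bromine) | COc1cc([Li])cc(OC)c1O[C@H](CO[Si](C)(C)C(C)(C)C)[C@H](O[Si](C)(C)C(C)(C)C)c1cc(OC)c(O[Si](C(C)C)(C(C)C)C(C)C)c(OC)c1 | intermediate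
15 | ArC-carboxylic acid | COc1cc(C(=O)O)cc(OC)c1O[C@H](CO[Si](C)(C)C(C)(C)C)[C@H](O[Si](C)(C)C(C)(C)C)c1cc(OC)c(O[Si](C(C)C)(C(C)C)C(C)C)c(OC)c1 | intermediate
16 | Meldrum's acid | CC1(C)OC(=O)CC(=O)O1 | starting material
17 | 5-[ArC(hydroxy)methylidene]-2,2-dimethyl-1,3-dioxane-4,6-dione | CC1(C)OC(=O)C(=C(O)c2cc(OC)c(O[C@H](CO[Si](C)(C)C(C)(C)C)[C@H](O[Si](C)(C)C(C)(C)C)c3cc(OC)c(O[Si](C(C)C)(C(C)C)C(C)C)c(OC)c3)c(OC)c2)C(=O)O1 | intermediate
18 | aroylketene ArC–C(=O)–CH=C=O | O=C=CC(=O)c1cc(OC)c(O[C@H](CO[Si](C)(C)C(C)(C)C)[C@H](O[Si](C)(C)C(C)(C)C)c2cc(OC)c(O[Si](C(C)C)(C(C)C)C(C)C)c(OC)c2)c(OC)c1 | intermediate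
19 | (R)-1-ArG-prop-2-en-1-yl 3-ArC-3-oxopropanoate | COc1cc([C@H](OC(=O)CC(=O)c2cc(OC)c(O[C@H](CO[Si](C)(C)C(C)(C)C)[C@H](O[Si](C)(C)C(C)(C)C)c3cc(OC)c(O[Si](C(C)C)(C(C)C)C(C)C)c(OC)c3)c(OC)c2)C=C)ccc1O[Si](C(C)C)(C(C)C)C(C)C | intermediate
20 | (R)-1-ArG-prop-2-en-1-yl 2-diazo-3-ArC-3-oxopropanoate | COc1cc([C@H](OC(=O)C(=[N+]=[N-])C(=O)c2cc(OC)c(O[C@H](CO[Si](C)(C)C(C)(C)C)[C@H](O[Si](C)(C)C(C)(C)C)c3cc(OC)c(O[Si](C(C)C)(C(C)C)C(C)C)c(OC)c3)c(OC)c2)C=C)ccc1O[Si](C(C)C)(C(C)C)C(C)C | intermediate
21 | (1S,4R,5R)-1-(ArC-carbonyl)-4-ArG-3-oxabicyclo[3.1.0]hexan-2-one (aryl trans to the cyclopropane methylene) | COc1cc([C@@H]2OC(=O)[C@@]3(C(=O)c4cc(OC)c(O[C@H](CO[Si](C)(C)C(C)(C)C)[C@H](O[Si](C)(C)C(C)(C)C)c5cc(OC)c(O[Si](C(C)C)(C(C)C)C(C)C)c(OC)c5)c(OC)c4)C[C@@H]23)ccc1O[Si](C(C)C)(C(C)C)C(C)C | intermediate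
22 | ammonium enolate zwitterion (DABCO on C9, enolate over C9'–C8'–C7') | COc1cc([C@@H]2OC(=O)C(=C([O-])c3cc(OC)c(O[C@H](CO[Si](C)(C)C(C)(C)C)[C@H](O[Si](C)(C)C(C)(C)C)c4cc(OC)c(O[Si](C(C)C)(C(C)C)C(C)C)c(OC)c4)c(OC)c3)[C@H]2C[N+]23CCN(CC2)CC3)ccc1O[Si](C(C)C)(C(C)C)C(C)C | intermediate
23 | (5S,6R)-2-ArC-6-ArG-3,7-dioxabicyclo[3.3.0]oct-1-en-8-one | COc1cc([C@@H]2OC(=O)C3=C(c4cc(OC)c(O[C@H](CO[Si](C)(C)C(C)(C)C)[C@H](O[Si](C)(C)C(C)(C)C)c5cc(OC)c(O[Si](C(C)C)(C(C)C)C(C)C)c(OC)c5)c(OC)c4)OC[C@@H]23)ccc1O[Si](C(C)C)(C(C)C)C(C)C | intermediate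
24 | (1R,2S,5S,6R)-2-ArC-6-ArG-3,7-dioxabicyclo[3.3.0]octan-8-one (7R,8S,7'S,8'R) | COc1cc([C@@H]2OC(=O)[C@@H]3[C@H]2CO[C@@H]3c2cc(OC)c(O[C@H](CO[Si](C)(C)C(C)(C)C)[C@H](O[Si](C)(C)C(C)(C)C)c3cc(OC)c(O[Si](C(C)C)(C(C)C)C(C)C)c(OC)c3)c(OC)c2)ccc1O[Si](C(C)C)(C(C)C)C(C)C | intermediate
25 | (R)-ArG-[(3S,4S,5S)-5-ArC-4-(hydroxymethyl)oxolan-3-yl]methanol | COc1cc([C@H](O)[C@@H]2CO[C@H](c3cc(OC)c(O[C@H](CO[Si](C)(C)C(C)(C)C)[C@H](O[Si](C)(C)C(C)(C)C)c4cc(OC)c(O[Si](C(C)C)(C(C)C)C(C)C)c(OC)c4)c(OC)c3)[C@@H]2CO)ccc1O[Si](C(C)C)(C(C)C)C(C)C | intermediate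
26 | primary (C9') methanesulfonate of 25 | COc1cc([C@H](O)[C@@H]2CO[C@H](c3cc(OC)c(O[C@H](CO[Si](C)(C)C(C)(C)C)[C@H](O[Si](C)(C)C(C)(C)C)c4cc(OC)c(O[Si](C(C)C)(C(C)C)C(C)C)c(OC)c4)c(OC)c3)[C@@H]2COS(C)(=O)=O)ccc1O[Si](C(C)C)(C(C)C)C(C)C | intermediate
27 | (1S,2S,5S,6R)-2-ArC-6-ArG-3,7-dioxabicyclo[3.3.0]octane (tetrasilyl ether of the target) | COc1cc([C@@H]2OC[C@@H]3[C@H]2CO[C@@H]3c2cc(OC)c(O[C@H](CO[Si](C)(C)C(C)(C)C)[C@H](O[Si](C)(C)C(C)(C)C)c3cc(OC)c(O[Si](C(C)C)(C(C)C)C(C)C)c(OC)c3)c(OC)c2)ccc1O[Si](C(C)C)(C(C)C)C(C)C | intermediate
28 | CNP0317965.1, (7R,8S,7'S,8'S,7''R,8''R) | COc1cc([C@@H]2OC[C@@H]3[C@H]2CO[C@@H]3c2cc(OC)c(O[C@H](CO)[C@H](O)c3cc(OC)c(O)c(OC)c3)c(OC)c2)ccc1O | target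

## Step count and least certain steps

Total: 18 steps. Longest linear sequence: 14 steps (steps 5 to 18 from 7 and 8; the same count from 5 through steps 4 and 6 to 18).

Step 14 (key step). The zwitterion may collapse back to 21 faster than it closes on oxygen at temperatures the phenolic silyl ethers tolerate, so conversion could stall or desilylation set in. The fallback sets out from 21 and returns at 23, and separates opening from closure. Stoichiometric MgI2 in THF opens the cyclopropane at C9 (Lewis-acid-assisted homoconjugate addition of iodide) to the isolable iodomethyl keto lactone F1. F1 is then closed with Ag2CO3 in toluene, where halophilic activation of the C9–I bond under non-basic conditions favours attack by the enol oxygen.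

Step 13. Facial selectivity at C8 may be poor (aryl cis to the cyclopropane), and the electrophilic carbenoid may be diverted into the electron-rich guaiacyl ring. The fallback sets out from 19 and returns at 21 (no new compound, F0). It is a one-electron oxidative cyclisation with Mn(OAc)3·2H2O and Cu(OAc)2·H2O in EtOH/AcOH at rt: the trivalent manganese enolate gives the C8' radical, which cyclises 5-exo onto C8; the C9 radical is oxidised by divalent copper and closes to the cyclopropane. No carbenoid is involved and step 12 is not needed.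

Step 15. Hydrogen uptake by the tetrasubstituted push–pull alkene may be sluggish, and forcing conditions could bring hydrogenolysis of the benzylic C–O bonds or arene saturation. The fallback sets out from 23 and returns at 24 (no new compound, F0). It is an electron-transfer conjugate reduction with SmI2, HMPA and t-BuOH in THF at −78 °C: C7' and then the lactone enolate carbon C8' are protonated from the convex face, cis fusion again fixes C8', and no C–O bond meets a hydrogenation catalyst.

Step 11. The acidic acyl Meldrum's acid at 85 °C may ionise the electron-rich allylic alcohol or ester 19, with allylic transposition to the cinnamyl isomer and erosion of C7. The fallback sets out from 4 and 15 and returns at 19. Alcohol 4 is acetylated (Ac2O, pyridine) to the acetate F2, and 15 is converted with carbonyldiimidazole into the acyl imidazolide F3. The lithium enolate of F2 (LiN(SiMe3)2, 2.2 equiv, THF, −78 °C) is then acylated by F3 in a crossed Claisen condensation, below −40 °C and without acid.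

Step 3. Slow epoxidation of the monosubstituted alkene may let titanium-induced ionisation of the benzylic alcohol compete, giving an incomplete resolution. The fallback sets out from 3 and returns at 4. Immobilised Candida antarctica lipase B and vinyl acetate in hexane acylate the R enantiomer to the acetate F4; the unreacted S alcohol is separated, and F4 is cleaved with i-Bu2AlH in CH2Cl2 at −78 °C to 4.

## Further compounds

F1 | step 14 | (4R,5R)-3-(ArC-carbonyl)-4-(iodomethyl)-5-ArG-oxolan-2-one (C8' epimers/enol) | COc1cc([C@@H]2OC(=O)C(C(=O)c3cc(OC)c(O[C@H](CO[Si](C)(C)C(C)(C)C)[C@H](O[Si](C)(C)C(C)(C)C)c4cc(OC)c(O[Si](C(C)C)(C(C)C)C(C)C)c(OC)c4)c(OC)c3)[C@H]2CI)ccc1O[Si](C(C)C)(C(C)C)C(C)C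
F0 | step 13 | none | none
F0 | step 15 | none | none
F2 | step 11 | (R)-1-ArG-prop-2-en-1-yl acetate | COc1cc([C@H](OC(C)=O)C=C)ccc1O[Si](C(C)C)(C(C)C)C(C)C
F3 | step 11 | 1-(ArC-carbonyl)imidazole | COc1cc(C(=O)n2ccnc2)cc(OC)c1O[C@H](CO[Si](C)(C)C(C)(C)C)[C@H](O[Si](C)(C)C(C)(C)C)c1cc(OC)c(O[Si](C(C)C)(C(C)C)C(C)C)c(OC)c1
F4 | step 3 | (R)-1-ArG-prop-2-en-1-yl acetate | COc1cc([C@H](OC(C)=O)C=C)ccc1O[Si](C(C)C)(C(C)C)C(C)C
A1 | alternative 1 | trans,trans-trisubstituted lactone with the anti aldol carbinol | COc1cc(C2(SCCCS2)[C@@H]2[C@@H](COC(c3ccccc3)(c3ccccc3)c3ccccc3)OC(=O)[C@H]2[C@H](O)c2cc(OC)c(O[C@H](CO[Si](C)(C)C(C)(C)C)[C@H](O[Si](C)(C)C(C)(C)C)c3cc(OC)c(O[Si](C(C)C)(C(C)C)C(C)C)c(OC)c3)c(OC)c2)ccc1O[Si](C(C)C)(C(C)C)C(C)C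
A2 | alternative 1 | (S)-5-(trityloxymethyl)furan-2(5H)-one | O=C1C=C[C@@H](COC(c2ccccc2)(c2ccccc2)c2ccccc2)O1
A3 | alternative 1 | 2-lithio-2-ArG-1,3-dithiane | COc1cc(C2([Li])SCCCS2)ccc1O[Si](C(C)C)(C(C)C)C(C)C
A4 | alternative 1 | ArC-carbaldehyde | COc1cc(C=O)cc(OC)c1O[C@H](CO[Si](C)(C)C(C)(C)C)[C@H](O[Si](C)(C)C(C)(C)C)c1cc(OC)c(O[Si](C(C)C)(C(C)C)C(C)C)c(OC)c1
A5 | alternative 2 | cis-fused lactone ester with endo ArC group | O=C1OC[C@@H]2[C@@]1(C(=O)OC)CO[C@@H]2c1cc(OC)c(O[C@H](CO[Si](C)(C)C(C)(C)C)[C@H](O[Si](C)(C)C(C)(C)C)c2cc(OC)c(O[Si](C(C)C)(C(C)C)C(C)C)c(OC)c2)c(OC)c1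
A6 | alternative 2 | threo (R)-ArC-[(R)-oxiran-2-yl]methanol | O[C@@H]([C@H]1CO1)c1cc(OC)c(O[C@H](CO[Si](C)(C)C(C)(C)C)[C@H](O[Si](C)(C)C(C)(C)C)c2cc(OC)c(O[Si](C(C)C)(C(C)C)C(C)C)c(OC)c2)c(OC)c1
A7 | alternative 2 | dimethyl methylenemalonate | C=C(C(=O)OC)C(=O)OC
A8 | alternative 3 | endo-ArC, exo-ArG furofuranone (identical with 24) | COc1cc([C@@H]2OC(=O)[C@@H]3[C@H]2CO[C@@H]3c2cc(OC)c(O[C@H](CO[Si](C)(C)C(C)(C)C)[C@H](O[Si](C)(C)C(C)(C)C)c3cc(OC)c(O[Si](C(C)C)(C(C)C)C(C)C)c(OC)c3)c(OC)c2)ccc1O[Si](C(C)C)(C(C)C)C(C)C
A9 | alternative 3 | (4S,5R)-3-diazo-4-[(ArC-methoxy)methyl]-5-ArG-oxolan-2-one | COc1cc([C@@H]2OC(=O)C(=[N+]=[N-])[C@H]2COCc2cc(OC)c(O[C@H](CO[Si](C)(C)C(C)(C)C)[C@H](O[Si](C)(C)C(C)(C)C)c3cc(OC)c(O[Si](C(C)C)(C(C)C)C(C)C)c(OC)c3)c(OC)c2)ccc1O[Si](C(C)C)(C(C)C)C(C)C
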